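**Retrosynthetic overview**
- Last event: acid-mediated cyclodehydration of an o-hydroxyaryl 1,3-diketone closes the pyranone (O1–C2), and the same acid removes a MOM group from the 3'-oxygen.
- Key disconnection: the C3–C4 bond, made by Rh(III)-catalysed aldehyde C–H activation of 2-hydroxy-3,4-dimethoxybenzaldehyde and carbene insertion from a B-ring β-keto sulfoxonium ylide. No acetophenone, chalcone or Baker–Venkataraman step is used.
- The ylide comes from methyl 3-hydroxy-4,5-dimethoxybenzoate by MOM protection and C-acylation of dimethylsulfoxonium methylide.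
- Ring order: rings A and B are bought intact; ring C is formed last, in the same pot as the C–C coupling.

Assumption: the target is an achiral, planar flavone with no stereocentre, so "single enantiomer" requires no stereocontrol and the SMILES is taken as written.

**Step 1**
Reactants: 1 methyl 3-hydroxy-4,5-dimethoxybenzoate
Product: 2 methyl 3,4-dimethoxy-5-(methoxymethoxy)benzoate
Conditions: NaH (1.2 equiv), MOMCl (1.3 equiv), THF/DMF, 0 °C to rt
Reagents that add atoms: chloromethyl methyl ether (MOMCl), COCCl
Why: Williamson-type O-alkylation (MOM protection) of the only acidic site, the sodium phenoxide reacting with the very electrophilic α-chloro ether at 0 °C while the methyl ester and aryl methyl ethers are inert; no stereocentre is formed.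

**Step 2**
Reactants: 2 methyl 3,4-dimethoxy-5-(methoxymethoxy)benzoate
Product: 3 2-[dimethyl(oxo)-λ6-sulfanylidene]-1-[3,4-dimethoxy-5-(methoxymethoxy)phenyl]ethan-1-one (β-keto sulfoxonium ylide)
Conditions: Me3S(O)I (3 equiv), KOtBu (3 equiv), THF, reflux 2 h; then 2, reflux
Reagents that add atoms: trimethylsulfoxonium iodide, C[S+](C)(C)=O.[I-] (converted in the flask by KOtBu into dimethylsulfoxonium methylide, C[S+](C)(=O)[CH2-])
Why: nucleophilic acyl substitution of the methyl ester by dimethylsulfoxonium methylide (Corey–Chaykovsky reagent used for C-acylation), the first-formed β-keto sulfoxonium salt being deprotonated at once to the carbonyl-stabilised ylide, which resists further attack, while the MOM acetal and aryl ethers tolerate the base.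

**Step 3**
Reactants: 3 β-keto sulfoxonium ylide; 4 2-hydroxy-3,4-dimethoxybenzaldehyde (1.5 equiv)
Product: 7 3'-hydroxy-4',5',7,8-tetramethoxyflavone, via MOM diketone 5 (not isolated), via MOM flavone 6 (not isolated)
Conditions: [Cp*RhCl2]2 (4 mol%), AgSbF6 (16 mol%), NaOAc (0.5 equiv), DCE, 80 °C, slow addition of 3; then conc. HCl, MeOH, 60 °C
Reagents that add atoms: none
Why: phenoxide-directed Rh(III) aldehyde C–H activation of 4 gives a five-membered acyl-rhodacycle that takes up ylide 3 as a carbene with loss of DMSO, migratory insertion and protodemetalation give 1,3-diketone 5 (C–H acylmethylation with a sulfoxonium ylide as carbene surrogate), and the acid stage then effects the classical cyclodehydration of the o-hydroxyaryl 1,3-diketone to the pyranone and methanolysis of the MOM acetal; the product is achiral, so no stereocentre has to be set.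

**Compound list**
1 | methyl 3-hydroxy-4,5-dimethoxybenzoate | COC(=O)c1cc(O)c(OC)c(OC)c1 | starting material
2 | methyl 3,4-dimethoxy-5-(methoxymethoxy)benzoate | COCOc1cc(C(=O)OC)cc(OC)c1OC | intermediate
3 | 2-[dimethyl(oxo)-λ6-sulfanylidene]-1-[3,4-dimethoxy-5-(methoxymethoxy)phenyl]ethan-1-one | COCOc1cc(C(=O)C=S(C)(C)=O)cc(OC)c1OC | intermediate
4 | 2-hydroxy-3,4-dimethoxybenzaldehyde | COc1ccc(C=O)c(O)c1OC | starting material
5 | 1-(2-hydroxy-3,4-dimethoxyphenyl)-3-[3,4-dimethoxy-5-(methoxymethoxy)phenyl]propane-1,3-dione (MOM diketone) | COCOc1cc(C(=O)CC(=O)c2ccc(OC)c(OC)c2O)cc(OC)c1OC | intermediate (not isolated)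
6 | 2-[3,4-dimethoxy-5-(methoxymethoxy)phenyl]-7,8-dimethoxy-4H-chromen-4-one (MOM flavone) | COCOc1cc(-c2cc(=O)c3ccc(OC)c(OC)c3o2)cc(OC)c1OC | intermediate (not isolated)
7 | 3'-hydroxy-4',5',7,8-tetramethoxyflavone | COc1cc(-c2cc(=O)c3ccc(OC)c(OC)c3o2)cc(O)c1OC | target

**Total step count:** 3
**Longest linear sequence:** 3 steps (1 → 2 → 3 → 7; aldehyde 4 is bought)

**Steps most likely to fail, with fallbacks**

Step 3 (highest risk). The ylide can self-annulate through ketone-directed ortho C–H activation of its own arene, the carbene can insert into the phenol O–H, and the acyl-rhodium species can decarbonylate. The fallback abandons C–H activation and sets out from ester 2. The lithium dianion of purchased 1-(2-hydroxy-3,4-dimethoxyphenyl)ethan-1-one F1 (LiHMDS 3.2 equiv, THF, −78 °C) is C-acylated by 2 on warming to rt in a crossed Claisen condensation. This gives MOM diketone 5, where the route is rejoined, and 5 is carried to 7 by the acid stage of step 3 (conc. HCl, MeOH, 60 °C).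

Step 2. The methyl ester carries a para-methoxy group and is electron-rich, so acyl substitution by the methylide may be slow or incomplete. The fallback sets out from 2 and replaces the unactivated ester by an activated one. Saponification (LiOH, THF/H2O, rt) gives 3,4-dimethoxy-5-(methoxymethoxy)benzoic acid F2. Coupling with 4-nitrophenol (EDC·HCl, DMAP, CH2Cl2) gives 4-nitrophenyl 3,4-dimethoxy-5-(methoxymethoxy)benzoate F3. F3 reacts with dimethylsulfoxonium methylide (Me3S(O)I, KOtBu, THF, 0 °C to rt) to give ylide 3, where the route is rejoined.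

Step 1. MOMCl is a regulated reagent, and a MOM group that partly falls off under the Lewis-acidic Rh/Ag stage would expose a free phenol during the coupling. The fallback sets out from 1 and uses a benzyl ether removed in a separate, neutral final operation:
- BnBr, K2CO3, DMF gives methyl 3-(benzyloxy)-4,5-dimethoxybenzoate F4.
- Me3S(O)I, KOtBu, THF, reflux gives 1-[3-(benzyloxy)-4,5-dimethoxyphenyl]-2-[dimethyl(oxo)-λ6-sulfanylidene]ethan-1-one F5.
- Rh(III) coupling with 4 under the step 3 conditions gives 1-[3-(benzyloxy)-4,5-dimethoxyphenyl]-3-(2-hydroxy-3,4-dimethoxyphenyl)propane-1,3-dione F6.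
- Conc. HCl, MeOH, 60 °C closes F6 to 2-[3-(benzyloxy)-4,5-dimethoxyphenyl]-7,8-dimethoxy-4H-chromen-4-one F7.
- Hydrogenolysis (H2, 10% Pd/C, EtOAc, rt) gives 7, where the route is rejoined.

**Further compounds**
F1 | step 3 | 1-(2-hydroxy-3,4-dimethoxyphenyl)ethan-1-one (purchased building block of the fallback) | CC(=O)c1ccc(OC)c(OC)c1O
F2 | step 2 | 3,4-dimethoxy-5-(methoxymethoxy)benzoic acid | COCOc1cc(C(=O)O)cc(OC)c1OC
F3 | step 2 | 4-nitrophenyl 3,4-dimethoxy-5-(methoxymethoxy)benzoate | COCOc1cc(C(=O)Oc2ccc([N+](=O)[O-])cc2)cc(OC)c1OC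
F4 | step 1 | methyl 3-(benzyloxy)-4,5-dimethoxybenzoate | COC(=O)c1cc(OC)c(OC)c(OCc2ccccc2)c1
F5 | step 1 | 1-[3-(benzyloxy)-4,5-dimethoxyphenyl]-2-[dimethyl(oxo)-λ6-sulfanylidene]ethan-1-one | CS(C)(=O)=CC(=O)c1cc(OC)c(OC)c(OCc2ccccc2)c1
F6 | step 1 | 1-[3-(benzyloxy)-4,5-dimethoxyphenyl]-3-(2-hydroxy-3,4-dimethoxyphenyl)propane-1,3-dione | COc1ccc(C(=O)CC(=O)c2cc(OC)c(OC)c(OCc3ccccc3)c2)c(O)c1OC
F7 | step 1 | 2-[3-(benzyloxy)-4,5-dimethoxyphenyl]-7,8-dimethoxy-4H-chromen-4-one | COc1cc(-c2cc(=O)c3ccc(OC)c(OC)c3o2)cc(OCc4ccccc4)c1OC
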